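**Retrosynthetic overview**
- Feature: in the indane core (five-membered ring C1–C2–C3–C3a–C7a fused to the resorcinol ring), C1 carries the exocyclic carbonyl carbon C8 and is bonded to arene carbon C7a, which is meta to both ring oxygens (on C4 and C6) and so is not reachable by electrophilic substitution. The groups on C1, C2 (3,5-dihydroxyphenyl) and C3 (4-hydroxyphenyl) are all cis.
- Last disconnections: the six O–methyl bonds (BBr3) and the C8–aryl bond (aryl Grignard reagent on an N-methoxy-N-methyl amide).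
- Key disconnection: C1–C7a, by a photochemical Wolff ring contraction of a cis-3,4-diaryl-2-diazo-1-tetralone. The ketene is trapped by N,O-dimethylhydroxylamine and C1 is set by protonation on the face away from the aryl groups.
- Diazo ketone: from diazo transfer on the tetralone, which comes from benzylic oxidation of a cis-1,2-diaryltetralin. The two aryl centers come from asymmetric hydrogenation of a 1,2-diaryl-3,4-dihydronaphthalene built from 6,8-dimethoxy-1-tetralone (α-arylation, enol triflate, Suzuki coupling).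
- Ring order: the six-membered carbocycle is closed first (step 1) and is contracted to the five-membered ring in step 9.

Key step: step 9

Remarks on the chemistry:
- Indane numbering is used for the target, which is the all-cis (1R,2R,3R) isomer.
- Assumption: the sense of induction in step 5 cannot be predicted with confidence for this olefin. The (S)-ligand is named; its antipode is to be used if a test run shows the opposite sense.
- Compound 13 is used as the free base and 17 as the commercial THF solution.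

**Step 1**
Reactants: 1 4-(3,5-dimethoxyphenyl)butanoic acid
Product: 2 6,8-dimethoxy-3,4-dihydronaphthalen-1(2H)-one
Conditions: (CF3CO)2O (1.5 equiv), CF3CO2H, 0 °C to rt
Reagents that add atoms: none
Why: Intramolecular Friedel–Crafts acylation through the mixed trifluoroacetic anhydride should close the six-membered ring at the position ortho to the chain, which is activated by one ortho and one para methoxy group and is the same on both sides of the symmetric arene.

**Step 2**
Reactants: 2 6,8-dimethoxy-3,4-dihydronaphthalen-1(2H)-one; 3 1-bromo-3,5-dimethoxybenzene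
Product: 4 rac-2-(3,5-dimethoxyphenyl)-6,8-dimethoxy-3,4-dihydronaphthalen-1(2H)-one
Conditions: Pd(OAc)2 (2 mol%), 2-dicyclohexylphosphino-2',4',6'-triisopropylbiphenyl (XPhos, 4 mol%), NaOtBu (2.2 equiv), toluene, 80 °C
Reagents that add atoms: none
Why: Palladium-catalyzed α-arylation of a ketone enolate (Buchwald–Hartwig type) should arylate C2, the only enolizable carbon, and the more acidic product rests as its enolate and resists a second arylation; the C2 stereocenter forms racemic and is erased in step 3.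

**Step 3**
Reactants: 4 rac-2-(3,5-dimethoxyphenyl)-6,8-dimethoxy-3,4-dihydronaphthalen-1(2H)-one
Product: 6 2-(3,5-dimethoxyphenyl)-6,8-dimethoxy-3,4-dihydronaphthalen-1-yl trifluoromethanesulfonate, via potassium enolate 5 (not isolated)
Conditions: KN(SiMe3)2 (1.2 equiv), THF, −78 °C; then PhNTf2 (1.3 equiv), −78 °C to rt
Reagents that add atoms: N-phenylbis(trifluoromethanesulfonimide), O=S(=O)(N(c1ccccc1)S(=O)(=O)C(F)(F)F)C(F)(F)F
Why: O-Sulfonylation of the potassium enolate, which can form only toward C2, is the standard enol triflate synthesis and fixes the tetrasubstituted C1=C2 double bond without the carbonyl addition that an easily enolized, peri-hindered ketone would resist.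

**Step 4**
Reactants: 6 2-(3,5-dimethoxyphenyl)-6,8-dimethoxy-3,4-dihydronaphthalen-1-yl trifluoromethanesulfonate; 7 4-methoxyphenylboronic acid
Product: 8 3-(3,5-dimethoxyphenyl)-5,7-dimethoxy-4-(4-methoxyphenyl)-1,2-dihydronaphthalene
Conditions: Pd(OAc)2 (5 mol%), 2-dicyclohexylphosphino-2',6'-dimethoxybiphenyl (SPhos, 10 mol%), K3PO4 (3 equiv), toluene/H2O 10:1, 90 °C
Reagents that add atoms: none
Why: Suzuki–Miyaura coupling of an enol triflate with an arylboronic acid, run with a bulky electron-rich biarylphosphine to cope with the tetrasubstituted site next to the peri methoxy group, should replace the triflate by the 4-methoxyphenyl group with the double bond held in place.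

**Step 5**
Reactants: 8 3-(3,5-dimethoxyphenyl)-5,7-dimethoxy-4-(4-methoxyphenyl)-1,2-dihydronaphthalene
Product: 9 (1R,2S)-2-(3,5-dimethoxyphenyl)-6,8-dimethoxy-1-(4-methoxyphenyl)-1,2,3,4-tetrahydronaphthalene (aryl groups cis)
Conditions: [Ir(cod)(L)]BArF (3 mol%; cod = 1,5-cyclooctadiene, L = (S)-4-tert-butyl-2-[2-(diphenylphosphino)phenyl]-4,5-dihydrooxazole, BArF = tetrakis[3,5-bis(trifluoromethyl)phenyl]borate), H2 (50 bar), CH2Cl2, 25–40 °C
Reagents that add atoms: none
Why: Iridium-catalyzed asymmetric hydrogenation of an unfunctionalized tetrasubstituted aryl olefin with a cationic phosphine–oxazoline complex should add both hydrogens to one face of the C=C bond, so that the two aryl groups end up cis, while the chiral ligand selects the olefin face and sets both stereocenters as (1R,2S).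

**Step 6**
Reactants: 9 (1R,2S)-2-(3,5-dimethoxyphenyl)-6,8-dimethoxy-1-(4-methoxyphenyl)-1,2,3,4-tetrahydronaphthalene
Product: 10 (3S,4R)-3-(3,5-dimethoxyphenyl)-5,7-dimethoxy-4-(4-methoxyphenyl)-3,4-dihydronaphthalen-1(2H)-one (aryl groups cis)
Conditions: CrO3 (3 equiv), AcOH/H2O 9:1, 15 °C
Reagents that add atoms: chromium trioxide, O=[Cr](=O)=O
Why: Benzylic oxidation of a tetralin methylene to the 1-tetralone with CrO3 in aqueous acetic acid should take the C4 methylene, the only unhindered benzylic C–H site, because the tertiary C1–H and C2–H bonds are shielded by the peri methoxy group and the cis aryl groups; the stereocenters are untouched and the ketone has no epimerizable α-center.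

**Step 7**
Reactants: 10 (3S,4R)-3-(3,5-dimethoxyphenyl)-5,7-dimethoxy-4-(4-methoxyphenyl)-3,4-dihydronaphthalen-1(2H)-one
Product: 11 (3S,4R)-3-(3,5-dimethoxyphenyl)-2-(hydroxymethylidene)-5,7-dimethoxy-4-(4-methoxyphenyl)-3,4-dihydronaphthalen-1(2H)-one (enol form of the 2-formyl ketone)
Conditions: NaH (3 equiv), HCO2Et (5 equiv), cat. EtOH, THF, 0 °C to rt; aq. HCl work-up
Reagents that add atoms: ethyl formate, CCOC=O
Why: Crossed Claisen condensation of the ketone enolate, which can form only at C2, with ethyl formate should give the 2-formyl ketone as its hydrogen-bonded hydroxymethylidene enol, so that no new stereocenter arises and C3 stays untouched.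

**Step 8**
Reactants: 11 (3S,4R)-3-(3,5-dimethoxyphenyl)-2-(hydroxymethylidene)-5,7-dimethoxy-4-(4-methoxyphenyl)-3,4-dihydronaphthalen-1(2H)-one
Product: 12 (3S,4R)-2-diazo-3-(3,5-dimethoxyphenyl)-5,7-dimethoxy-4-(4-methoxyphenyl)-3,4-dihydronaphthalen-1(2H)-one
Conditions: 4-acetamidobenzenesulfonyl azide (1.3 equiv), Et3N (2 equiv), MeCN, 0 °C to rt
Reagents that add atoms: 4-acetamidobenzenesulfonyl azide, CC(=O)Nc1ccc(cc1)S(=O)(=O)N=[N+]=[N-]
Why: Regitz deformylative diazo transfer, in which the enolate of the formyl ketone attacks the terminal azide nitrogen and the formyl group leaves as the N-formyl sulfonamide, should give the 2-diazo ketone without disturbing C3 or C4.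

**Step 9**
Reactants: 12 (3S,4R)-2-diazo-3-(3,5-dimethoxyphenyl)-5,7-dimethoxy-4-(4-methoxyphenyl)-3,4-dihydronaphthalen-1(2H)-one; 13 N,O-dimethylhydroxylamine
Product: 16 (1R,2R,3R)-2-(3,5-dimethoxyphenyl)-N,4,6-trimethoxy-3-(4-methoxyphenyl)-N-methyl-2,3-dihydro-1H-indene-1-carboxamide (all-cis), via indanylidene ketene 14 (not isolated), via amide enol 15 (not isolated)
Conditions: hν (365 nm LED), 13 (5 equiv), degassed THF, −40 °C
Reagents that add atoms: none
Why: Excitation of the cyclic diazo ketone, which is locked s-cis, expels N2 with a concerted 1,2-shift of arene carbon C8a of the tetralone (C7a of the indane) from the carbonyl carbon to the diazo carbon and gives indanylidene ketene 14; this is the Wolff rearrangement in its well-known ring-contraction mode on 2-diazo-1-tetralones with nucleophilic capture of the ketene. The five-membered ring is thus closed by ring contraction (C1–C7a forms as C8–C7a breaks inside the six-membered ring), not by cyclization of a chain, so no other closure mode competes and only the aryl carbon can migrate. Amine 13 adds to the ketene carbon in the plane of the ketene and gives amide enol 15, in which C1 is trigonal. The new stereocenter C1 is set when 15 is protonated on carbon: the cis aryl groups on C2 and C3 cover one face of the enol, the proton should arrive on the open face, and the carboxamide is thereby placed on the aryl-bearing face, which gives the all-cis (1R) amide. The step needs this kinetic facial selectivity to persist, and the low temperature together with the weak basicity of 13 should keep the contra-thermodynamic C1 center from equilibrating. The C3 and C4 centers of 12 are not touched, and the locked s-cis geometry should favor aryl migration over a 1,2-hydride shift from C3.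

**Step 10**
Reactants: 16 (1R,2R,3R)-2-(3,5-dimethoxyphenyl)-N,4,6-trimethoxy-3-(4-methoxyphenyl)-N-methyl-2,3-dihydro-1H-indene-1-carboxamide; 17 4-methoxyphenylmagnesium bromide
Product: 19 [(1R,2R,3R)-2-(3,5-dimethoxyphenyl)-4,6-dimethoxy-3-(4-methoxyphenyl)-2,3-dihydro-1H-inden-1-yl](4-methoxyphenyl)methanone (all-cis), via magnesium hemiaminal chelate 18 (not isolated)
Conditions: 17 (3 equiv, 0.5 M in THF), THF, −20 to 0 °C; cold sat. aq. NH4Cl
Reagents that add atoms: none
Why: Weinreb ketone synthesis, in which the aryl Grignard reagent adds once to the N-methoxy-N-methyl amide and gives a magnesium-chelated tetrahedral adduct that neither collapses nor enolizes before the cold, mildly acidic quench, so that over-addition is avoided and the C1 configuration should be kept.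

**Step 11**
Reactants: 19 [(1R,2R,3R)-2-(3,5-dimethoxyphenyl)-4,6-dimethoxy-3-(4-methoxyphenyl)-2,3-dihydro-1H-inden-1-yl](4-methoxyphenyl)methanone
Product: 21 [(1R,2R,3R)-2-(3,5-dihydroxyphenyl)-4,6-dihydroxy-3-(4-hydroxyphenyl)-2,3-dihydro-1H-inden-1-yl](4-hydroxyphenyl)methanone, via hexakis(dibromoboryl) ether 20 (not isolated)
Conditions: BBr3 (12 equiv), CH2Cl2, −78 to 0 °C; ice-water quench
Reagents that add atoms: none
Why: Lewis acid-mediated cleavage of aryl methyl ethers by BBr3 (bromide attack on the O-methyl carbon of each boron-complexed ether, then hydrolysis of the B–O bonds) should free all six phenols, and the low temperature and cold aqueous quench are chosen to keep the enolizable C1 center from epimerizing.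

**Compound list**
1 | 4-(3,5-dimethoxyphenyl)butanoic acid | COc1cc(CCCC(=O)O)cc(OC)c1 | starting material
2 | 6,8-dimethoxy-3,4-dihydronaphthalen-1(2H)-one | O=C1CCCc2cc(OC)cc(OC)c12 | intermediate
3 | 1-bromo-3,5-dimethoxybenzene | COc1cc(Br)cc(OC)c1 | starting material
4 | rac-2-(3,5-dimethoxyphenyl)-6,8-dimethoxy-3,4-dihydronaphthalen-1(2H)-one | O=C1C(c2cc(OC)cc(OC)c2)CCc2cc(OC)cc(OC)c12 | intermediate
5 | potassium 2-(3,5-dimethoxyphenyl)-6,8-dimethoxy-3,4-dihydronaphthalen-1-olate (not isolated) | [K+].[O-]C1=C(c2cc(OC)cc(OC)c2)CCc2cc(OC)cc(OC)c12 | intermediate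
6 | 2-(3,5-dimethoxyphenyl)-6,8-dimethoxy-3,4-dihydronaphthalen-1-yl trifluoromethanesulfonate | O=S(=O)(OC1=C(c2cc(OC)cc(OC)c2)CCc2cc(OC)cc(OC)c12)C(F)(F)F | intermediate
7 | 4-methoxyphenylboronic acid | COc1ccc(B(O)O)cc1 | starting material
8 | 3-(3,5-dimethoxyphenyl)-5,7-dimethoxy-4-(4-methoxyphenyl)-1,2-dihydronaphthalene | COc1ccc(cc1)C1=C(c2cc(OC)cc(OC)c2)CCc2cc(OC)cc(OC)c12 | intermediate
9 | (1R,2S)-2-(3,5-dimethoxyphenyl)-6,8-dimethoxy-1-(4-methoxyphenyl)-1,2,3,4-tetrahydronaphthalene (cis) | C1C[C@H](c2cc(OC)cc(OC)c2)[C@H](c2ccc(OC)cc2)c2c(OC)cc(OC)cc12 | intermediate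
10 | (3S,4R)-3-(3,5-dimethoxyphenyl)-5,7-dimethoxy-4-(4-methoxyphenyl)-3,4-dihydronaphthalen-1(2H)-one (cis) | O=C1C[C@H](c2cc(OC)cc(OC)c2)[C@H](c2ccc(OC)cc2)c2c(OC)cc(OC)cc12 | intermediate
11 | (3S,4R)-3-(3,5-dimethoxyphenyl)-2-(hydroxymethylidene)-5,7-dimethoxy-4-(4-methoxyphenyl)-3,4-dihydronaphthalen-1(2H)-one | O=C1C(=CO)[C@H](c2cc(OC)cc(OC)c2)[C@H](c2ccc(OC)cc2)c2c(OC)cc(OC)cc12 | intermediate
12 | (3S,4R)-2-diazo-3-(3,5-dimethoxyphenyl)-5,7-dimethoxy-4-(4-methoxyphenyl)-3,4-dihydronaphthalen-1(2H)-one | O=C1C(=[N+]=[N-])[C@H](c2cc(OC)cc(OC)c2)[C@H](c2ccc(OC)cc2)c2c(OC)cc(OC)cc12 | intermediate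
13 | N,O-dimethylhydroxylamine | CNOC | starting material
14 | cis-2-(3,5-dimethoxyphenyl)-4,6-dimethoxy-3-(4-methoxyphenyl)indan-1-ylidene ketene, (2S,3R) (not isolated) | O=C=C1c2cc(OC)cc(OC)c2[C@@H](c2ccc(OC)cc2)[C@H]1c1cc(OC)cc(OC)c1 | intermediate
15 | amide enol: [cis-2-(3,5-dimethoxyphenyl)-4,6-dimethoxy-3-(4-methoxyphenyl)indan-1-ylidene][methoxy(methyl)amino]methanol (not isolated) | CON(C)C(O)=C1c2cc(OC)cc(OC)c2[C@@H](c2ccc(OC)cc2)[C@H]1c1cc(OC)cc(OC)c1 | intermediate
16 | (1R,2R,3R)-2-(3,5-dimethoxyphenyl)-N,4,6-trimethoxy-3-(4-methoxyphenyl)-N-methyl-2,3-dihydro-1H-indene-1-carboxamide (all-cis) | CON(C)C(=O)[C@H]1c2cc(OC)cc(OC)c2[C@@H](c2ccc(OC)cc2)[C@H]1c1cc(OC)cc(OC)c1 | intermediate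
17 | 4-methoxyphenylmagnesium bromide | COc1ccc([Mg]Br)cc1 | starting material
18 | bromomagnesium alkoxide of the tetrahedral adduct of 16 and 17 (magnesium hemiaminal chelate, not isolated) | CON(C)C(O[Mg]Br)(c1ccc(OC)cc1)[C@H]1c2cc(OC)cc(OC)c2[C@@H](c2ccc(OC)cc2)[C@H]1c1cc(OC)cc(OC)c1 | intermediate
19 | [(1R,2R,3R)-2-(3,5-dimethoxyphenyl)-4,6-dimethoxy-3-(4-methoxyphenyl)-2,3-dihydro-1H-inden-1-yl](4-methoxyphenyl)methanone (all-cis) | O=C(c1ccc(OC)cc1)[C@H]1c2cc(OC)cc(OC)c2[C@@H](c2ccc(OC)cc2)[C@H]1c1cc(OC)cc(OC)c1 | intermediate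
20 | hexakis(dibromoboryl) ether of the target (not isolated) | O=C(c1ccc(OB(Br)Br)cc1)[C@H]1c2cc(OB(Br)Br)cc(OB(Br)Br)c2[C@@H](c2ccc(OB(Br)Br)cc2)[C@H]1c1cc(OB(Br)Br)cc(OB(Br)Br)c1 | intermediate
21 | [(1R,2R,3R)-2-(3,5-dihydroxyphenyl)-4,6-dihydroxy-3-(4-hydroxyphenyl)-2,3-dihydro-1H-inden-1-yl](4-hydroxyphenyl)methanone | O=C(c1ccc(O)cc1)[C@H]1c2cc(O)cc(O)c2[C@@H](c2ccc(O)cc2)[C@H]1c1cc(O)cc(O)c1 | target

Total step count: 11. Longest linear sequence: 11 steps (1 to 21).

**Steps most likely to fail**

Step 5. The tetrasubstituted diaryl olefin, crowded further by the peri methoxy group, may be reduced only sluggishly by the cationic iridium catalyst, or with poor discrimination between its two faces. The fallback replaces asymmetric catalysis by racemic hydrogenation and a resolution through reagent-controlled reduction; it sets out from 8 and comes back at 10.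
- Hydrogenation of 8 over Pd on carbon (H2, EtOAc/AcOH) should give, by syn addition on the metal surface, the racemic cis-2-(3,5-dimethoxyphenyl)-6,8-dimethoxy-1-(4-methoxyphenyl)tetralin F1.
- CrO3 oxidation as in step 6 then gives the racemic cis-3,4-diaryl tetralone F2.
- Reduction of F2 with BH3·SMe2 under (S)-2-methyl-CBS-oxazaborolidine should turn both ketone enantiomers into (1R)-carbinols, which are diastereomers of one another: the (1R,3S,4R)-tetralol F3 and the (1R,3R,4S)-tetralol F4.
- After separation on silica, Dess–Martin oxidation of F3 returns 10.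

Step 6. Hydrogen abstraction at the diarylmethine C1–H, which is electronically the most activated benzylic site, or oxidation of the methoxy-substituted rings may compete with oxidation of the C4 methylene. The fallback carries the ketone oxygen from the start as a ketal; it sets out from bromide 3 and boronic acid 7, which are joined to a new commercial ketone, and comes back at 10.
- Commercial 5,7-dimethoxy-3,4-dihydronaphthalen-1(2H)-one F5 is converted (ethylene glycol, HC(OEt)3, TsOH) into 1,1-(ethylenedioxy)-5,7-dimethoxytetralin F6.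
- Its only remaining benzylic methylene, which is ortho and para to the methoxy groups, is oxidized under non-acidic conditions (CrO3·3,5-dimethylpyrazole, CH2Cl2, −20 °C) to 4,4-(ethylenedioxy)-6,8-dimethoxy-3,4-dihydronaphthalen-1(2H)-one F7.
- α-Arylation with 3 as in step 2 gives the 2-(3,5-dimethoxyphenyl) keto ketal F8.
- Tf2O with 2,6-di-tert-butyl-4-methylpyridine gives the enol triflate F9.
- Suzuki–Miyaura coupling with 7 as in step 4 gives the 3,4-diaryl-1,2-dihydronaphthalene ketal F10.
- Hydrogenation as in step 5 gives the cis-(3S,4R) diaryl ketal F11, and aqueous HCl in THF releases 10.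

Step 9. Protonation of the amide enol at C1 may not be face-selective enough, or the all-cis amide may epimerize under the photolysis conditions, so that C1-epimeric mixtures result. The fallback separates ring contraction from the stereo-defining protonation; it sets out from 12 and comes back at 16.
- Photolysis of 12 in methanol/THF traps ketene 14 as the methyl indane-1-carboxylate F12, taken on as whatever C1 mixture forms.
- LiN(iPr)2 in THF at −78 °C converts it into the lithium ester enolate F13.
- Quenching at −78 °C with a bulky proton acid (2,6-di-tert-butyl-4-methylphenol) should protonate C1 on the face away from the aryl groups and give the all-cis (1R,2R,3R) methyl ester F14.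
- Aminolysis with the aluminum amide made from AlMe3 and N,O-dimethylhydroxylamine hydrochloride (CH2Cl2, 0 °C to rt) gives 16.

**Further compounds**
F1 | step 5 | rac-cis-2-(3,5-dimethoxyphenyl)-6,8-dimethoxy-1-(4-methoxyphenyl)-1,2,3,4-tetrahydronaphthalene (racemate, one enantiomer drawn) | C1C[C@H](c2cc(OC)cc(OC)c2)[C@H](c2ccc(OC)cc2)c2c(OC)cc(OC)cc12
F2 | step 5 | rac-cis-3-(3,5-dimethoxyphenyl)-5,7-dimethoxy-4-(4-methoxyphenyl)-3,4-dihydronaphthalen-1(2H)-one (racemate, one enantiomer drawn) | O=C1C[C@H](c2cc(OC)cc(OC)c2)[C@H](c2ccc(OC)cc2)c2c(OC)cc(OC)cc12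
F3 | step 5 | (1R,3S,4R)-3-(3,5-dimethoxyphenyl)-5,7-dimethoxy-4-(4-methoxyphenyl)-1,2,3,4-tetrahydronaphthalen-1-ol | O[C@@H]1C[C@H](c2cc(OC)cc(OC)c2)[C@H](c2ccc(OC)cc2)c2c(OC)cc(OC)cc12
F4 | step 5 | (1R,3R,4S)-3-(3,5-dimethoxyphenyl)-5,7-dimethoxy-4-(4-methoxyphenyl)-1,2,3,4-tetrahydronaphthalen-1-ol | O[C@@H]1C[C@@H](c2cc(OC)cc(OC)c2)[C@@H](c2ccc(OC)cc2)c2c(OC)cc(OC)cc12
F5 | step 6 | 5,7-dimethoxy-3,4-dihydronaphthalen-1(2H)-one | O=C1CCCc2c(OC)cc(OC)cc12
F6 | step 6 | 1,1-(ethylenedioxy)-5,7-dimethoxy-1,2,3,4-tetrahydronaphthalene | O1CCOC12CCCc3c(OC)cc(OC)cc23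
F7 | step 6 | 4,4-(ethylenedioxy)-6,8-dimethoxy-3,4-dihydronaphthalen-1(2H)-one | O1CCOC12CCC(=O)c3c(OC)cc(OC)cc23
F8 | step 6 | rac-2-(3,5-dimethoxyphenyl)-4,4-(ethylenedioxy)-6,8-dimethoxy-3,4-dihydronaphthalen-1(2H)-one | O1CCOC12CC(c3cc(OC)cc(OC)c3)C(=O)c3c(OC)cc(OC)cc23
F9 | step 6 | 2-(3,5-dimethoxyphenyl)-4,4-(ethylenedioxy)-6,8-dimethoxy-3,4-dihydronaphthalen-1-yl trifluoromethanesulfonate | O1CCOC12CC(c3cc(OC)cc(OC)c3)=C(OS(=O)(=O)C(F)(F)F)c3c(OC)cc(OC)cc23
F10 | step 6 | 3-(3,5-dimethoxyphenyl)-1,1-(ethylenedioxy)-5,7-dimethoxy-4-(4-methoxyphenyl)-1,2-dihydronaphthalene | O1CCOC12CC(c3cc(OC)cc(OC)c3)=C(c3ccc(OC)cc3)c3c(OC)cc(OC)cc23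
F11 | step 6 | (3S,4R)-3-(3,5-dimethoxyphenyl)-1,1-(ethylenedioxy)-5,7-dimethoxy-4-(4-methoxyphenyl)-1,2,3,4-tetrahydronaphthalene (cis) | O1CCOC12C[C@H](c3cc(OC)cc(OC)c3)[C@H](c3ccc(OC)cc3)c3c(OC)cc(OC)cc23
F12 | step 9 | methyl (2R,3R)-2-(3,5-dimethoxyphenyl)-4,6-dimethoxy-3-(4-methoxyphenyl)-2,3-dihydro-1H-indene-1-carboxylate (C1 undefined) | COC(=O)C1c2cc(OC)cc(OC)c2[C@@H](c2ccc(OC)cc2)[C@H]1c1cc(OC)cc(OC)c1
F13 | step 9 | lithium enolate of the methyl ester (lithium ketene acetal, cis-2,3-diaryl) | [Li+].COC([O-])=C1c2cc(OC)cc(OC)c2[C@@H](c2ccc(OC)cc2)[C@H]1c1cc(OC)cc(OC)c1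
F14 | step 9 | methyl (1R,2R,3R)-2-(3,5-dimethoxyphenyl)-4,6-dimethoxy-3-(4-methoxyphenyl)-2,3-dihydro-1H-indene-1-carboxylate (all-cis) | COC(=O)[C@H]1c2cc(OC)cc(OC)c2[C@@H](c2ccc(OC)cc2)[C@H]1c1cc(OC)cc(OC)c1
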